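You can count the length of a chain without seeing one: divide the monomer in chains by the chains begun.

common to all: initiator 38 µM
- green: free monomer 0.0070 M; run made earlier
- Wednesday's: free monomer 0.014 M; time 25 h
- Monday's: free monomer 0.014 M; time 8.0 h

green run (percent of the free monomer charged)

| time / h | monomer in chains / % | free monomer / % |
|---|---|---|
| 0.667 | 0.2 | 99.5 |
| 2.00 | 3.2 | 96.6 |
| 3.00 | 6.3 | 93.8 |
| 5.00 | 12.6 | 86.5 |

(each reading ± 0.5 percentage points)

- the average divides the monomer in chains by the number of chains begun, living and dead together
- the earlier runs do not show the number of chains; that part of a forecast is a guess

- which of the two ends with the longer chains by the average number of monomer units in a chain (chains begun, living or dead) ("neither" if they lie within 10%) (Wednesday's / Monday's / neither)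
- average number of monomer units in a chain (chains begun, living or dead) at the end, Wednesday's
- average number of monomer units in a chain (chains begun, living or dead) at the end, Monday's

1. Suppose each initiator begins one chain; that is my guess, since these runs show no chain count. Wednesday's and Monday's flasks then both have a ceiling of 368 turnovers, the turnover ceiling: [free monomer] charged divided by [initiator] charged, the units per chain at full conversion. The average length (number-average degree of polymerisation) is this ceiling times the share in chains.

2. The share comes from the green run, by two independent ways. Between 2.00 h and 5.00 h, the monomer-in-chains column gains 9.4 percentage points, and the free-monomer column loses 10 points.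

3. These differ by 0.6 points, and a reading has a standard deviation of 0.5 points, so I trust both and take their mean: 0.0325 h⁻¹.

4. I assume that free monomer in Wednesday's and Monday's flasks loses that share of what is left each hour, as read in the green run, counted from the charge. My reckoning gives Monday's 22.9% in chains, so a length of 84.3. Wednesday's, with the same ceiling but a longer time, gets 55.6%, so 205.

5. The forecast names Wednesday's, with 195 for Wednesday's and 76 for Monday's. Its ground: “I assume the same k and lag at double the monomer concentration”. Its numbers are lower than mine; its reasoning counts a lag, and mine counts from the charge.

6. The flasks give Wednesday's: 253 for Wednesday's and 115 for Monday's.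

    free monomer + initiator → living end + monomer in chains (k = 65.0 M⁻¹ h⁻¹)
    free monomer + living end → monomer in chains + living end, rate k2*[living end]*[free monomer] (k = 1700 M⁻¹ h⁻¹)
    monomer in chains + living end → free monomer + living end, rate k3*[living end] as long as [monomer in chains] is above zero (k = 3.30 h⁻¹)
    2 initiator → spent initiator (k = 510 M⁻¹ h⁻¹)

Monday's has 30.6% in chains at 8.00 h, and that share of 368 is 113, against 115. Wednesday's has 67.2% at 25.0 h, which gives 247, against 253. The forecast's 76 for Monday's is 20.7% of that ceiling. A neighbour of Monday's, charged with 0.056 M of free monomer and read at 8.00 h, has a ceiling of 1470. Its 37.8% in chains makes 557, and that flask gives 560.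

The runs are simulated for an exercise.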